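Ring A is built, not functionalised. It is disconnected across C7–C8 and C4a–C8a (plus C6–C7) into a 3-ethoxy-4-(piperidin-2-yl)cyclobutenone and (triisopropylsilyloxy)acetylene. One thermal benzannulation assembles the 1,3,5-trioxygenated ring A around C6, which already carries the intact C2' stereocentre of (R)-homopipecolic acid. The three oxygens emerge differentiated: C5 as ethyl ether, C7 as free phenol, and C8a, para to C6, as silyl ether reserved as O1 of ring C. The precursor is an N-methoxycarbonyl cyclobutenone made by ketene–ethoxyacetylene cycloaddition; its carbamate later becomes the N-methyl group.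

Key step: step 4

Remark: flavone numbering is used for ring A (C4a, C5 to C8, C8a) and primed numbers for the piperidine; cyclobutenone 7 is carried as both epimers at its ring sp3 carbon, which ends as aromatic C6, and 1 is taken as the free amino acid.

Step 1
Reactants: 1 (R)-2-(piperidin-2-yl)acetic acid; 2 methyl chloroformate
Product: 3 (R)-2-[1-(methoxycarbonyl)piperidin-2-yl]acetic acid
Conditions: ClCO2Me (1.2 equiv), NaOH (2.5 equiv), H2O/THF, 0 °C → rt; then aq. HCl to pH 2
Reagents that add atoms: none
Why: Schotten–Baumann N-acylation of the secondary amine gives the carbamate, which makes nitrogen non-basic for the ketene chemistry and is the latent N-methyl group; the (R) centre at C2' comes from the chiral pool and is not involved.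

Step 2
Reactants: 3 (R)-2-[1-(methoxycarbonyl)piperidin-2-yl]acetic acid; 4 ethoxyacetylene
Product: 7 methyl (2R)-2-(2-ethoxy-4-oxocyclobut-2-en-1-yl)piperidine-1-carboxylate, via acid chloride 5 (not isolated), via ketene 6 (not isolated)
Conditions: (COCl)2 (1.2 equiv), DMF (cat.), CH2Cl2, 0 °C → rt, concentrate; then ethoxyacetylene (3 equiv), Et3N (1.3 equiv, slow addition), Et2O, 0 °C → rt; chromatography on Et3N-deactivated silica
Reagents that add atoms: none
Why: Et3N dehydrochlorinates acid chloride 5 at its α-CH2 to aldoketene 6, which the electron-rich ynol ether traps in situ in a regioselective ketene–alkyne [2+2] cycloaddition (alkyne CH carbon to ketene carbonyl carbon) to give the 3-ethoxycyclobutenone; C2' lies β to the acyl carbon and is not enolised, and the new ring sp3 centre may be a mixture because it later becomes aromatic C6.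

Step 3
Reactants: 8 acetylene
Product: 11 (triisopropylsilyloxy)acetylene, via lithium acetylide 9 (not isolated), via lithium ethynolate 10 (not isolated)
Conditions: HC≡CH (excess, sat. in THF), n-BuLi (1.0 equiv), −78 °C; t-BuOOLi (1.0 equiv, premixed from t-BuOOH and LiN(SiMe3)2 at −78 °C), −78 → −20 °C; i-Pr3SiOTf (1.05 equiv), −78 → 0 °C; pentane/cold aq. NaHCO3, distillation
Reagents that add atoms: tert-butyl hydroperoxide, CC(C)(C)OO; triisopropylsilyl triflate, CC(C)[Si](C(C)C)(C(C)C)OS(=O)(=O)C(F)(F)F
Why: The acetylide carbon attacks the electrophilic peroxide oxygen (oxidation of a lithium acetylide with lithium tert-butyl peroxide) to give the ynolate, which the bulky silyl triflate silylates on oxygen to the ynol silyl ether; excess acetylene and temperatures below −20 °C should hold back disproportionation to Li2C2.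

Step 4
Reactants: 7 methyl (2R)-2-(2-ethoxy-4-oxocyclobut-2-en-1-yl)piperidine-1-carboxylate; 11 (triisopropylsilyloxy)acetylene
Product: 16 methyl (R)-2-[2-ethoxy-6-hydroxy-4-(triisopropylsilyloxy)phenyl]piperidine-1-carboxylate, via vinylketene 12 (not isolated), via vinylcyclobutenone 13 (not isolated), via dienylketene 14 (not isolated), via cyclohexadienone 15 (not isolated)
Conditions: 11 (1.5 equiv), toluene (0.5 M), 80 → 110 °C, sealed tube, Ar
Reagents that add atoms: none
Why: Thermal 4π electrocyclic opening of 7 (cleaving the bond between the carbonyl carbon and the piperidine-bearing carbon) gives vinylketene 12; the nucleophilic CH carbon of 11 attacks the ketene carbonyl carbon and the oxygen-bearing carbon closes onto the ketene α-carbon, a regioselective [2+2] that makes C7–C8 and C4a–C8a in vinylcyclobutenone 13. A second 4π opening gives dienylketene 14, whose thermally allowed disrotatory 6π electrocyclisation joins the ketene carbon to the piperidine-bearing carbon, re-forming C6–C7 and closing ring A as cyclohexadienone 15, which tautomerises to phenol 16. This is the cyclobutenone–heteroalkyne (Danheiser) benzannulation, well documented for siloxyalkynes. No stereocentre is created: C2' is a spectator that never becomes cationic, anionic or radical, and both epimers of 7 converge because the epimeric carbon becomes aromatic C6. The selectivity needed is the orientation of the ketene–alkyne [2+2], secured by the polarisation of the siloxyalkyne, which places OSi on C8a para to C6 and leaves the ketene oxygen as the C7 phenol next to the C5 ethyl ether.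

Step 5
Reactants: 16 methyl (R)-2-[2-ethoxy-6-hydroxy-4-(triisopropylsilyloxy)phenyl]piperidine-1-carboxylate
Product: 17 methyl (R)-2-[2,6-diethoxy-4-(triisopropylsilyloxy)phenyl]piperidine-1-carboxylate
Conditions: EtI (3 equiv), K2CO3 (2 equiv, anhydrous), acetone, 50 °C
Reagents that add atoms: ethyl iodide, CCI
Why: Williamson O-ethylation of the only free phenol under anhydrous carbonate conditions that leave the aryl silyl ether and the carbamate intact; with both oxygens ortho to C6 as ethyl ethers, the two remaining ring CH positions become equivalent for the later iodination.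

Step 6
Reactants: 17 methyl (R)-2-[2,6-diethoxy-4-(triisopropylsilyloxy)phenyl]piperidine-1-carboxylate
Product: 18 methyl (R)-2-(2,6-diethoxy-4-hydroxyphenyl)piperidine-1-carboxylate
Conditions: Bu4NF (1.1 equiv), AcOH (1.1 equiv), THF, 0 °C → rt
Reagents that add atoms: none
Why: Fluoride attacks silicon and cleaves the aryl O–Si bond (silyl ether deprotection), acetic acid buffering the phenoxide, so that only the oxygen para to C6, the future O1, is unmasked.

Step 7
Reactants: 18 methyl (R)-2-(2,6-diethoxy-4-hydroxyphenyl)piperidine-1-carboxylate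
Product: 19 (R)-3,5-diethoxy-4-(1-methylpiperidin-2-yl)phenol
Conditions: LiAlH4 (5 equiv), THF, 0 °C → reflux; aq. potassium sodium tartrate, extraction at pH 8–9
Reagents that add atoms: none
Why: Hydride reduction of the methyl carbamate proceeds through loss of methoxide and reduction of the resulting iminium to the N-methyl amine (carbamate-to-N-methyl reduction with LiAlH4), with the phenol only deprotonated and C2', which has no acidic or ionisable bond, unchanged.

Step 8
Reactants: 19 (R)-3,5-diethoxy-4-(1-methylpiperidin-2-yl)phenol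
Product: 20 (R)-3,5-diethoxy-2-iodo-4-(1-methylpiperidin-2-yl)phenol
Conditions: NIS (1.0 equiv), TsOH·H2O (1.1 equiv), MeCN, −20 → 0 °C; aq. Na2S2O3/NaHCO3
Reagents that add atoms: N-iodosuccinimide, O=C1CCC(=O)N1I
Why: Electrophilic aromatic iodination with NIS occurs ortho to the phenol at one of the two equivalent ring CH positions, each activated by all three oxygens; one equivalent at low temperature limits di-iodination, and N-protonation by TsOH shields the amine from oxidation and from retro-Mannich loss of the side chain.

Step 9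
Reactants: 20 (R)-3,5-diethoxy-2-iodo-4-(1-methylpiperidin-2-yl)phenol; 21 phenylacetylene
Product: 23 (R)-5,7-diethoxy-6-(1-methylpiperidin-2-yl)-2-phenyl-4H-chromen-4-one, via ynone 22 (not isolated)
Conditions: phenylacetylene (1.5 equiv), CO (20 bar), PdCl2(dppf) (5 mol %), Et2NH, 100 °C
Reagents that add atoms: carbon monoxide, [C-]#[O+]
Why: Zerovalent palladium formed in situ inserts into the C–I bond, CO insertion and alkynylation of the aroylpalladium give ynone 22 (carbonylative Sonogashira coupling), and diethylamine then mediates 6-endo closure of the phenol oxygen onto the ynone, as in the known carbonylative annulation of 2-iodophenols with terminal alkynes to flavones; C4a–C4, C4–C3 and O1–C2 are formed without touching C2'.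

Step 10
Reactants: 23 (R)-5,7-diethoxy-6-(1-methylpiperidin-2-yl)-2-phenyl-4H-chromen-4-one
Product: 24 (R)-5,7-dihydroxy-6-(1-methylpiperidin-2-yl)-2-phenyl-4H-chromen-4-one
Conditions: BBr3 (6 equiv), CH2Cl2, −78 °C → rt; MeOH quench, aq. NaHCO3 to pH 7–8
Reagents that add atoms: none
Why: BBr3 complexes the ether oxygens and bromide removes both ethyl groups (Lewis-acid aryl ether cleavage, the C5 ether assisted by chelation to the C4 carbonyl), while the boron-bound or protonated nitrogen cannot expel C2' as an iminium, so the (R) centre from the chiral pool should reach 24 unchanged.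

Compound list
1 | (R)-2-(piperidin-2-yl)acetic acid | OC(=O)C[C@H]1CCCCN1 | starting material
2 | methyl chloroformate | COC(=O)Cl | starting material
3 | (R)-2-[1-(methoxycarbonyl)piperidin-2-yl]acetic acid | OC(=O)C[C@H]1CCCCN1C(=O)OC | intermediate
4 | ethoxyacetylene | CCOC#C | starting material
5 | methyl (R)-2-(2-chloro-2-oxoethyl)piperidine-1-carboxylate (acid chloride) | ClC(=O)C[C@H]1CCCCN1C(=O)OC | intermediate
6 | methyl (R)-2-(2-oxoethenyl)piperidine-1-carboxylate (ketene) | O=C=C[C@H]1CCCCN1C(=O)OC | intermediate
7 | methyl (2R)-2-(2-ethoxy-4-oxocyclobut-2-en-1-yl)piperidine-1-carboxylate, both epimers at the ring sp3 carbon | CCOC1=CC(=O)C1[C@H]1CCCCN1C(=O)OC | intermediate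
8 | acetylene | C#C | starting material
9 | lithium acetylide | [Li]C#C | intermediate
10 | lithium ethynolate | [Li]OC#C | intermediate
11 | (triisopropylsilyloxy)acetylene | C#CO[Si](C(C)C)(C(C)C)C(C)C | intermediate
12 | methyl (2R)-2-[(1Z)-2-ethoxy-4-oxobuta-1,3-dien-1-yl]piperidine-1-carboxylate (vinylketene, geometry expected from outward rotation) | O=C=C/C(OCC)=C/[C@H]1CCCCN1C(=O)OC | intermediate
13 | methyl (2R)-2-[(1Z)-2-ethoxy-2-[4-oxo-2-(triisopropylsilyloxy)cyclobut-2-en-1-yl]ethenyl]piperidine-1-carboxylate (vinylcyclobutenone, ring sp3 carbon unassigned) | O=C1C=C(O[Si](C(C)C)(C(C)C)C(C)C)C1/C(OCC)=C/[C@H]1CCCCN1C(=O)OC | intermediate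
14 | methyl (2R)-2-[(1Z,3E)-2-ethoxy-6-oxo-4-(triisopropylsilyloxy)hexa-1,3,5-trien-1-yl]piperidine-1-carboxylate (dienylketene) | O=C=C/C(O[Si](C(C)C)(C(C)C)C(C)C)=C\C(OCC)=C\[C@H]1CCCCN1C(=O)OC | intermediate
15 | methyl (2R)-2-[2-ethoxy-6-oxo-4-(triisopropylsilyloxy)cyclohexa-2,4-dien-1-yl]piperidine-1-carboxylate (cyclohexadienone, ring sp3 carbon unassigned) | O=C1C=C(O[Si](C(C)C)(C(C)C)C(C)C)C=C(OCC)C1[C@H]1CCCCN1C(=O)OC | intermediate
16 | methyl (R)-2-[2-ethoxy-6-hydroxy-4-(triisopropylsilyloxy)phenyl]piperidine-1-carboxylate | CCOc1cc(O[Si](C(C)C)(C(C)C)C(C)C)cc(O)c1[C@H]1CCCCN1C(=O)OC | intermediate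
17 | methyl (R)-2-[2,6-diethoxy-4-(triisopropylsilyloxy)phenyl]piperidine-1-carboxylate | CCOc1cc(O[Si](C(C)C)(C(C)C)C(C)C)cc(OCC)c1[C@H]1CCCCN1C(=O)OC | intermediate
18 | methyl (R)-2-(2,6-diethoxy-4-hydroxyphenyl)piperidine-1-carboxylate | CCOc1cc(O)cc(OCC)c1[C@H]1CCCCN1C(=O)OC | intermediate
19 | (R)-3,5-diethoxy-4-(1-methylpiperidin-2-yl)phenol | CCOc1cc(O)cc(OCC)c1[C@H]1CCCCN1C | intermediate
20 | (R)-3,5-diethoxy-2-iodo-4-(1-methylpiperidin-2-yl)phenol | CCOc1cc(O)c(I)c(OCC)c1[C@H]1CCCCN1C | intermediate
21 | phenylacetylene | C#Cc1ccccc1 | starting material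
22 | 1-[2,4-diethoxy-6-hydroxy-3-[(2R)-1-methylpiperidin-2-yl]phenyl]-3-phenylprop-2-yn-1-one (ynone) | CCOc1cc(O)c(C(=O)C#Cc2ccccc2)c(OCC)c1[C@H]1CCCCN1C | intermediate
23 | (R)-5,7-diethoxy-6-(1-methylpiperidin-2-yl)-2-phenyl-4H-chromen-4-one | CCOc1cc2oc(-c3ccccc3)cc(=O)c2c(OCC)c1[C@H]1CCCCN1C | intermediate
24 | (R)-5,7-dihydroxy-6-(1-methylpiperidin-2-yl)-2-phenyl-4H-chromen-4-one | CN1CCCC[C@@H]1c1c(O)cc2oc(-c3ccccc3)cc(=O)c2c1O | target

Total step count: 10 (nine in the main line and one for alkyne 11).
Longest linear sequence: 9 steps, from 1 to 24 (steps 1, 2 and 4 to 10).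

Steps most likely to fail

Step 4. The electrocyclic opening of the vinylogous-ester cyclobutenone may be slower than the thermal isomerisation of 11 to a silylketene or its consumption by the product phenol, or the cascade may stall at 13. The fallback sets out from acid 3 and comes back at phenol 16, generating the same vinylketene 12 by base instead of by heat. Acid 3 is homologated (1,1'-carbonyldiimidazole, then Mg(O2CCH2CO2Et)2, THF) to ethyl (R)-4-[1-(methoxycarbonyl)piperidin-2-yl]-3-oxobutanoate F1. HC(OEt)3 with catalytic H2SO4 in EtOH gives the enol ether ethyl (E)-3-ethoxy-4-[(2R)-1-(methoxycarbonyl)piperidin-2-yl]but-2-enoate F2. LiOH in aqueous THF gives (E)-3-ethoxy-4-[(2R)-1-(methoxycarbonyl)piperidin-2-yl]but-2-enoic acid F3, and (COCl)2 gives (E)-3-ethoxy-4-[(2R)-1-(methoxycarbonyl)piperidin-2-yl]but-2-enoyl chloride F4. Et3N in toluene in the presence of 11 should effect 1,4-dehydrochlorination to 12 at room temperature. The [2+2], ring opening and 6π closure then need only the mild warming (about 60–80 °C) at which 4-vinylcyclobutenones open, giving 16.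

Step 3. Lithium acetylide may disproportionate to Li2C2 before oxygen transfer, and the ynolate may be silylated at carbon. The fallback replaces acetylene 8 by ethyl formate as the carbon source and comes back at ynolate 10 and alkyne 11. LiCHBr2 (from CH2Br2 and lithium 2,2,6,6-tetramethylpiperidide, THF, −78 °C) adds to ethyl formate, and LiN(SiMe3)2 converts the adduct into lithium 2,2-dibromoethen-1-olate F5. n-BuLi exchanges one bromine to give the carbenoid lithium 2-bromo-2-lithioethen-1-olate F6, which on warming rearranges to 10 (the ester-to-ynolate rearrangement of the Kowalski homologation). i-Pr3SiCl then gives 11.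

Step 9. Direct coupling without CO uptake (leading to a benzofuran), 5-exo closure to an aurone, capture of the aroylpalladium by diethylamine, or slow oxidative addition into the hindered electron-rich iodide may divert the cascade. The fallback sets out from iodophenol 20 and comes back at flavone 23 through ynone 22, here isolated. n-BuLi (2.2 equiv, THF, −78 °C) deprotonates the phenol and exchanges iodine for lithium to give lithium 3,5-diethoxy-2-lithio-4-[(2R)-1-methylpiperidin-2-yl]phenolate F7. This is acylated by N-methoxy-N-methyl-3-phenylprop-2-ynamide F8 (from 3-phenylpropiolic acid, (COCl)2, then MeONHMe·HCl and pyridine) to give 22 after work-up. Et2NH in EtOH (rt to 50 °C) then closes the pyranone by conjugate addition, cyclisation and loss of the amine to 23.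

Further compounds
F1 | step 4 | ethyl (R)-4-[1-(methoxycarbonyl)piperidin-2-yl]-3-oxobutanoate | CCOC(=O)CC(=O)C[C@H]1CCCCN1C(=O)OC
F2 | step 4 | ethyl (E)-3-ethoxy-4-[(2R)-1-(methoxycarbonyl)piperidin-2-yl]but-2-enoate | CCOC(=O)/C=C(/OCC)C[C@H]1CCCCN1C(=O)OC
F3 | step 4 | (E)-3-ethoxy-4-[(2R)-1-(methoxycarbonyl)piperidin-2-yl]but-2-enoic acid | OC(=O)/C=C(/OCC)C[C@H]1CCCCN1C(=O)OC
F4 | step 4 | (E)-3-ethoxy-4-[(2R)-1-(methoxycarbonyl)piperidin-2-yl]but-2-enoyl chloride | ClC(=O)/C=C(/OCC)C[C@H]1CCCCN1C(=O)OC
F5 | step 3 | lithium 2,2-dibromoethen-1-olate | [Li]OC=C(Br)Br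
F6 | step 3 | lithium 2-bromo-2-lithioethen-1-olate | [Li]OC=C([Li])Br
F7 | step 9 | lithium 3,5-diethoxy-2-lithio-4-[(2R)-1-methylpiperidin-2-yl]phenolate | [Li]Oc1cc(OCC)c([C@H]2CCCCN2C)c(OCC)c1[Li]
F8 | step 9 | N-methoxy-N-methyl-3-phenylprop-2-ynamide | CON(C)C(=O)C#Cc1ccccc1
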